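## The problem

The target is a 3,3'-linked dimer of two flavanones, a [3,3'-bichromane]-4,4'-dione. One half is 5,7-dihydroxy-4'-methoxyflavanone and the other is its 7-methyl ether. The four contiguous stereocentres C2, C3, C3' and C2' are all S. In both rings C the hydrogens at C2 and C3 are cis and the two halves are homochiral, so the skeleton is C2-symmetric apart from one O-methyl group. The cis arrangement is the less stable one: C3–H lies α to the C4 ketone and epimerises to trans under base, and the same enolate can expel O1 (retro-oxa-Michael) and scramble C2. Within one ring C2 can direct C3, because protonation of a C3=C4 enol derivative anti to the 2-aryl group gives the cis ring. Nothing in one half reliably directs the other, so the absolute sense of both halves has to come from a catalyst, late, and the ketones must not meet base afterwards. The central C3–C3' bond joins two tertiary carbons, each flanked by a ketone and an aryl-bearing carbon, and is far easier to carry from the start than to forge. The phloroglucinol rings are sensitive to oxidants and electrophiles, the aryl-diene intermediates are light-sensitive, and only one of two equivalent 7-hydroxyls is to be methylated. The feature that opens the plan is that each ring A (C4a, C5, C6, C7, C8, C8a) is an acylphloroglucinol: the C4 carbonyl sits on C4a, flanked by oxygens at C5 and C8a, with a third oxygen at C7. This is the folding pattern of a 3,5,7-triketo acid, which can be stored as a 4-hydroxy-6-(2-oxoalkyl)-2-pyrone.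

## Retrosynthesis

**18 to 17.** The three benzyl–oxygen bonds at O5, O5' and O7 are cut. Benzyl is chosen because hydrogenolysis is neutral and leaves the cis C3–H alone. Acyl groups would need base for removal, and silyl groups cannot be held on the chelated 5-hydroxyls. The precursor 17 has the full skeleton and all four stereocentres. The forward step must cleave three aryl benzyl ethers without opening the benzylic C2–O1 bond.

**17 to 15 (through 16).** The C2–H, C3–H, C2'–H and C3'–H bonds are removed, which erases all four stereocentres and leads to the flat 3,3'-biflavone 15. The neighbouring option, closing rings C by oxa-Michael addition from bis-chalcone 11, gives the trans rings under equilibration (mixture 12) and offers no absolute control. At the flavone level the whole stereochemical problem becomes one event carried out twice: hydride to C2 on a catalyst-chosen face, then a proton to C3 on the same face. Parking the product as the bis(silyl enol ether) 16 keeps the ketones away from base until a controlled protonation. Because the two halves are set independently, material of the wrong sense should mostly end up in a separable diastereomer.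

**15 to 14 to 13.** Three O–benzyl bonds and then one O–methyl bond (O7') are cut, leading to the symmetric tetraol 13. Placing the only basic alkylations here, before any stereocentre exists, removes the epimerisation risk that a final-step methylation would carry. The forward steps ask for alkylation of one of two equivalent, acidic 7-hydroxyls with the chelated 5-hydroxyls untouched (statistical), and then forcing benzylation of the remaining three phenols.

**13 to 11 (through 12).** The O1–C2 and O1'–C2' bonds and both C2=C3 unsaturations are removed, giving the acyclic bis(2'-hydroxychalcone) 11. Oxidative cyclisation of 2'-hydroxychalcones to flavones is standard, and it brings the 4-methoxyphenyl groups in at the aldehyde oxidation level. The forward step needs two oxa-Michael closures and dehydrogenation across C2–C3 rather than toward C3–C3'.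

**11 to 9 (through 10), the key disconnection.** In each ring A the C4a–C8a bond is cut, so both benzene rings disappear and two 4-hydroxy-2-pyrone rings take their place in 9. The alternative of joining a preformed trioxygenated benzene to the hindered diene diacid by electrophilic acylation would need phenol protection and a Lewis acid that the aryl-diene is unlikely to tolerate. The pyrone route fixes the oxygen pattern by construction and runs under mild base. The forward reaction must choose Claisen over aldol closure and leave both enones alone.

**9 to 6 and 7 (through 8).** The two bonds between each pyrone's exocyclic methylene and the side-chain carbonyl are cut. The dianion 8 of commercial pyrone 7 is a known carbon nucleophile at its methyl group, and diester 6 supplies both acyl groups at once. The forward step must favour 1,2- over 1,4-addition and must go twice.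

**6 to 5 to 4 to 3, then 1 and 2.** The two arylidene C=C bonds are cut by Stobbe condensations of diethyl succinate 1 with 4-methoxybenzaldehyde 2, with re-esterification in between. The C2–C3 bond of 1 becomes the C3–C3' bond of the target, so the most hindered bond of the molecule is never made. The Stobbe reaction gives E alkenes with the aryl group trans to the carbonyl.

## Roads not taken

**Alternative 1:** The cut is at C3–C3' and both benzylic C–O bonds, traced to oxidative coupling of two molecules of 4-hydroxycinnamic acid A1. In the forward step FeCl3 and O2 turn A1 into phenoxy radicals that join at the carbons α to the carboxyls, after which each carboxylate adds to the quinone methide of the other half and closes the cis-fused bis-lactone A2.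
- Merits: one step from the commodity acid A1 gives the central bond and a rigid bicycle with defined relative configuration at four carbons.
- Weak points: A2 is racemic and must be resolved. The α,α-coupling of A1 competes with other coupling modes of an unblocked phenol. The benzylic oxygens of A2 are carboxylate oxygens, not the ring A oxygens. Both lactones must therefore be opened, both rings A attached by C-acylation of a trioxygenated arene next to epimerisable centres, and both C2–O1 bonds re-formed at benzylic carbons whose configuration is then decided anew, most likely in favour of trans. The two 4'-hydroxyls must also be methylated selectively beside the ring A phenols.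
- Comparison: this road reaches the C3–C3' bond and a stereodefined core much faster than the chosen plan, which spends five steps before its key step and sets no stereocentre until step 10. Against that, the chosen plan builds the ring A oxygen pattern unambiguously, needs no resolution if step 10 performs, and never has to re-form C2–O1 with cis control.

**Alternative 2:** The cut is at both C2–aryl bonds. In the forward step 5,5',7,7'-tetrakis(benzyloxy)-3,3'-bichromone A3 takes up two molecules of 4-methoxyphenylboronic acid A4 under [Rh(C2H4)2Cl]2 and a chiral diene, and each rhodium enolate is protonated at C3 to give the tetrabenzyl bis-flavanone A5.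
- Merits: enantioselective arylation of chromones under [Rh(C2H4)2Cl]2 and a chiral diene is established, and the reacting alkene of A3 is trisubstituted, clearly less hindered than the tetrasubstituted alkene of 15. A5 differs from 17 only by a benzyl in place of the 7'-methyl. In stereochemical precedent this road is better than the chosen one.
- Weak points: 3-substituted, 5,7-dialkoxylated chromones are slow acceptors, and electron-rich A4 is prone to protodeboronation. The basic aqueous medium of the arylation can epimerise the cis product A5. The single O-methyl group would have to be introduced on the base-sensitive cis,cis flavanone, or an unsymmetrical bichromone prepared at the cost of convergence. A3 itself needs chromone formation, 3-halogenation and homocoupling.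
- Comparison: the chosen plan sets against this its cheap symmetric building blocks, desymmetrisation before any stereocentre exists, and a reduction product protected from epimerisation as 16. It cannot claim equal precedent for its stereo-defining step.

**Alternative 3:** The cut is at C3–C3' and a temporary C2–C2' bond, both made by [2+2] photodimerisation. In the forward step two molecules of 2-(4-methoxycinnamoyl)-1-methylimidazole A6 dimerise under visible light with Ir(C11H8N)3 as triplet sensitiser and a chiral phosphoric acid, giving the all-trans head-to-head cyclobutane A7.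
- Merits: C3 and C3' are set early by a demonstrated catalytic enantioselective reaction, and the acylimidazole groups that A6 carries into A7 are good handles for aryl ketone formation.
- Weak points: the C2–C2' bond of A7 must later be cleaved oxidatively with both carbons ending as C–O. Donor-substituted cyclobutanes tend to cyclorevert to the monomer A6, which would also break C3–C3', and a selective single-bond version is not available. C2 would then be set by trapping a benzylic cation, which favours trans. Both rings A must be added as aryl nucleophiles while C3 and C3' sit α to carbonyls.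
- Comparison: the first stereo step of this road is proven where that of the chosen plan is not. It does, however, need two unproven operations on the way to the cis rings against one in the chosen plan, and it buys rings A instead of building them.

Key step: step 6

Remark: the target is read as the (2S,2'S,3S,3'S) isomer with H-2 and H-3 cis in both rings C; in step 10 the ligand enantiomer that sends hydride to the required face of C2 is to be fixed on a monomeric 3-substituted flavone, both antipodes being equally available.

## Route

Step 1
Reactants: 1 diethyl succinate; 2 4-methoxybenzaldehyde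
Product: 3 (E)-3-(ethoxycarbonyl)-4-(4-methoxyphenyl)but-3-enoic acid
Conditions: KOtBu, t-BuOH, reflux; then aq. HCl
Reagents that add atoms: none
Why: Stobbe condensation: the succinate enolate adds to the aldehyde, the alkoxide lactonises onto the remote ester, and base-induced opening of the paraconate gives the half-ester with the aryl group trans to the retained ester (E).

Step 2
Reactants: 3 (E)-3-(ethoxycarbonyl)-4-(4-methoxyphenyl)but-3-enoic acid
Product: 4 diethyl (E)-2-(4-methoxybenzylidene)succinate
Conditions: EtOH, H2SO4 (cat.), reflux
Reagents that add atoms: ethanol, CCO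
Why: Fischer esterification of the unconjugated acid restores the second ester, so that the remaining methylene can be deprotonated for the next condensation.

Step 3
Reactants: 4 diethyl (E)-2-(4-methoxybenzylidene)succinate; 2 4-methoxybenzaldehyde
Product: 5 (2E,3E)-2,3-bis(4-methoxybenzylidene)succinic acid monoethyl ester
Conditions: KOtBu, t-BuOH, reflux, dark; then aq. HCl; crystallisation
Reagents that add atoms: none
Why: Second Stobbe condensation at the remaining methylene, the classical entry to bis(arylidene)succinic acids; the new alkene should again be E, and light is excluded because the aryl-diene photoisomerises.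

Step 4
Reactants: 5 (2E,3E)-2,3-bis(4-methoxybenzylidene)succinic acid monoethyl ester
Product: 6 diethyl (2E,3E)-2,3-bis(4-methoxybenzylidene)succinate
Conditions: EtI, K2CO3, DMF, 25 °C, dark
Reagents that add atoms: iodoethane, CCI
Why: SN2 O-alkylation of the potassium carboxylate avoids the acid and heat that would close the cyclic anhydride of this diacid.

Step 5
Reactants: 6 diethyl (2E,3E)-2,3-bis(4-methoxybenzylidene)succinate; 7 4-hydroxy-6-methyl-2H-pyran-2-one
Product: 9 6,6'-[(3E,4E)-3,4-bis(4-methoxybenzylidene)-2,5-dioxohexane-1,6-diyl]bis(4-hydroxy-2H-pyran-2-one), via pyrone dianion dilithium salt 8 (not isolated)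
Conditions: 7 (5 equiv), LiN(iPr)2 (10 equiv), THF/DMPU, −78 → −20 °C; add 6, −78 → 0 °C, dark; then aq. HCl
Reagents that add atoms: none
Why: Claisen-type C-acylation of the pyrone dianion at its 6-methyl carbon by esters is known; excess dianion is used because each new doubly activated methylene is deprotonated at once by a second equivalent. The hard lithium carbanion should attack the ester carbonyl, the β-carbon being trisubstituted and deactivated by the 4-methoxyphenyl group.

Step 6
Reactants: 9 6,6'-[(3E,4E)-3,4-bis(4-methoxybenzylidene)-2,5-dioxohexane-1,6-diyl]bis(4-hydroxy-2H-pyran-2-one)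
Product: 11 (2E,3E)-2,3-bis(4-methoxybenzylidene)-1,4-bis(2,4,6-trihydroxyphenyl)butane-1,4-dione, via open-chain bis(triketo ester) 10 (not isolated)
Conditions: Mg(OMe)2 (10 equiv, commercial solution), MeOH, reflux, argon, dark; then cold 1 M HCl
Reagents that add atoms: none
Why: Methoxide adds to the lactone carbonyl of each pyrone and opens it to the magnesium chelate of a methyl 3,5,7-trioxoalkanoate (10). In each arm the methylene between the C5 and C7 ketones then attacks the ester carbon in a Claisen (Dieckmann-type) condensation, a 6-exo-trig closure; loss of methanol and enolisation give the 2,4,6-trihydroxyphenyl ketone, so methanol is taken up and released and the step is an isomerisation. The closest known reaction is the Mg(OMe)2 recyclisation of 6-(2-oxoalkyl)-4-hydroxy-2-pyrones and of 3,5,7-triketo esters to acylphloroglucinols, including a cinnamoyl side chain; its double use on a cross-conjugated bis-enone is an application to a new molecule. Both rings A close in the same way and independently, the two arms being insulated by the twisted diene. No stereocentre is formed, and the E,E geometry should persist because neither alkene is deprotonated or attacked. The selectivity needed is Claisen closure over aldol closure of the ester-flanked methylene onto the C7 ketone, which would give resorcylate esters. Magnesium chelation of the 3,5-diketone secures it, by holding the C6 carbon nucleophilic beside the ester, and the C7 carbonyl is further protected by being a hindered, α-branched enone carbonyl. Any oxa-Michael closure toward 12 that begins here is harmless, since step 7 completes it.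

Step 7
Reactants: 11 (2E,3E)-2,3-bis(4-methoxybenzylidene)-1,4-bis(2,4,6-trihydroxyphenyl)butane-1,4-dione
Product: 13 5,5',7,7'-tetrahydroxy-2,2'-bis(4-methoxyphenyl)-4H,4'H-[3,3'-bichromene]-4,4'-dione, via biflavanone isomer mixture 12 (not isolated)
Conditions: DMSO, 60 °C, dark; then I2 (0.2 equiv), 120 °C
Reagents that add atoms: none
Why: Warming closes both rings C by intramolecular oxa-Michael addition of a 2'-hydroxyl to the enone (6-endo-trig). I2 in DMSO then dehydrogenates the flavanones by iodination at C3 and loss of HI toward C2, with DMSO returning HI to I2; the stereocentres of 12 are erased, so its isomer mixture does not matter.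

Step 8
Reactants: 13 5,5',7,7'-tetrahydroxy-2,2'-bis(4-methoxyphenyl)-4H,4'H-[3,3'-bichromene]-4,4'-dione
Product: 14 5,5',7-trihydroxy-7'-methoxy-2,2'-bis(4-methoxyphenyl)-4H,4'H-[3,3'-bichromene]-4,4'-dione
Conditions: MeI (1.0 equiv), K2CO3 (1.0 equiv), DMF, 0 → 25 °C
Reagents that add atoms: iodomethane, CI
Why: Williamson etherification; the 7-hydroxyls are much more acidic than the hydrogen-bonded 5-hydroxyls and react first. The two 7-hydroxyls are equivalent and remote, so monoalkylation is statistical; recovered 13 is resubmitted and the bis-ether is discarded.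

Step 9
Reactants: 14 5,5',7-trihydroxy-7'-methoxy-2,2'-bis(4-methoxyphenyl)-4H,4'H-[3,3'-bichromene]-4,4'-dione
Product: 15 5,5',7-tris(benzyloxy)-7'-methoxy-2,2'-bis(4-methoxyphenyl)-4H,4'H-[3,3'-bichromene]-4,4'-dione
Conditions: BnBr (5 equiv), K2CO3 (6 equiv), Bu4NI (cat.), DMF, 70 °C
Reagents that add atoms: benzyl bromide, BrCc1ccccc1
Why: Williamson benzylation under forcing conditions also breaks the chelate between 5-OH and the C4 carbonyl, so that the next step meets no acidic hydrogen.

Step 10
Reactants: 15 5,5',7-tris(benzyloxy)-7'-methoxy-2,2'-bis(4-methoxyphenyl)-4H,4'H-[3,3'-bichromene]-4,4'-dione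
Product: 17 (2S,2'S,3S,3'S)-5,5',7-tris(benzyloxy)-7'-methoxy-2,2'-bis(4-methoxyphenyl)-[3,3'-bichromane]-4,4'-dione, via bis(silyl enol ether) 16 (not isolated)
Conditions: Cu(OAc)2 (10 mol%), DTBM-SEGPHOS (11 mol%, the enantiomer that furnishes 17), (EtO)2MeSiH (6 equiv), toluene, 25 → 40 °C; then 1 M HCl, THF, −20 → 0 °C
Reagents that add atoms: none
Why: Proposed new method: the monovalent copper hydride formed from Cu(OAc)2, the bisphosphine and the silane should add hydride to C2 of each chromone (the β-carbon of a vinylogous ester) on the face chosen by the ligand, giving a copper enolate that the silane converts into the silyl enol ether while CuH is regenerated; the closest known reactions are the CuH-catalysed enantioselective conjugate reduction of β,β-disubstituted cyclic enones and of 2-substituted chromones, which has not been shown on a 2,3-disubstituted chromone with a tetrasubstituted C2=C3 bond. In 16 both ketones are masked against 1,2-reduction and both C3 centres against epimerisation; allylic strain with the C3 substituent holds each 2-aryl group pseudoaxial, so acid hydrolysis should protonate C3 and C3' anti to it and give H-2/H-3 cis in both rings. Because each half is set by the catalyst independently, material of the wrong sense should fall mainly into a separable unlike diastereomer.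

Step 11
Reactants: 17 (2S,2'S,3S,3'S)-5,5',7-tris(benzyloxy)-7'-methoxy-2,2'-bis(4-methoxyphenyl)-[3,3'-bichromane]-4,4'-dione
Product: 18 (2S,2'S,3S,3'S)-5,5',7-trihydroxy-7'-methoxy-2,2'-bis(4-methoxyphenyl)-[3,3'-bichromane]-4,4'-dione
Conditions: H2 (1 atm), Pd/C (10% Pd on carbon), EtOAc/MeOH, 25 °C
Reagents that add atoms: none
Why: Hydrogenolysis of aryl benzyl ethers over Pd/C is neutral, so the cis C3–H next to the ketone is not epimerised; the reaction is stopped after three equivalents of H2 to spare the benzylic C2–O1 bond.

## Compound list

1 | diethyl succinate | CCOC(=O)CCC(=O)OCC | starting material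
2 | 4-methoxybenzaldehyde | COc1ccc(C=O)cc1 | starting material
3 | (E)-3-(ethoxycarbonyl)-4-(4-methoxyphenyl)but-3-enoic acid | CCOC(=O)/C(=C/c1ccc(OC)cc1)CC(=O)O | intermediate
4 | diethyl (E)-2-(4-methoxybenzylidene)succinate | CCOC(=O)/C(=C/c1ccc(OC)cc1)CC(=O)OCC | intermediate
5 | (2E,3E)-2,3-bis(4-methoxybenzylidene)succinic acid monoethyl ester | CCOC(=O)/C(=C/c1ccc(OC)cc1)C(=C/c1ccc(OC)cc1)\C(=O)O | intermediate
6 | diethyl (2E,3E)-2,3-bis(4-methoxybenzylidene)succinate | CCOC(=O)/C(=C/c1ccc(OC)cc1)C(=C/c1ccc(OC)cc1)\C(=O)OCC | intermediate
7 | 4-hydroxy-6-methyl-2H-pyran-2-one | Cc1cc(O)cc(=O)o1 | starting material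
8 | dilithium salt of the dianion of 7 (4-oxido-6-methylide) | [Li+].[Li+].[CH2-]c1cc([O-])cc(=O)o1 | intermediate (not isolated)
9 | 6,6'-[(3E,4E)-3,4-bis(4-methoxybenzylidene)-2,5-dioxohexane-1,6-diyl]bis(4-hydroxy-2H-pyran-2-one) | O=c1cc(O)cc(CC(=O)/C(=C/c2ccc(OC)cc2)C(=C/c2ccc(OC)cc2)\C(=O)Cc2cc(O)cc(=O)o2)o1 | intermediate
10 | dimethyl (8E,9E)-8,9-bis(4-methoxybenzylidene)-3,5,7,10,12,14-hexaoxohexadecanedioate (present as its magnesium chelate) | COC(=O)CC(=O)CC(=O)CC(=O)/C(=C/c1ccc(OC)cc1)C(=C/c1ccc(OC)cc1)\C(=O)CC(=O)CC(=O)CC(=O)OC | intermediate (not isolated)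
11 | (2E,3E)-2,3-bis(4-methoxybenzylidene)-1,4-bis(2,4,6-trihydroxyphenyl)butane-1,4-dione | O=C(/C(=C/c1ccc(OC)cc1)C(=C/c1ccc(OC)cc1)\C(=O)c1c(O)cc(O)cc1O)c1c(O)cc(O)cc1O | intermediate
12 | 5,5',7,7'-tetrahydroxy-2,2'-bis(4-methoxyphenyl)-[3,3'-bichromane]-4,4'-dione, mixture of diastereomers | COc1ccc(C2Oc3cc(O)cc(O)c3C(=O)C2C2C(=O)c3c(O)cc(O)cc3OC2c2ccc(OC)cc2)cc1 | intermediate (not isolated)
13 | 5,5',7,7'-tetrahydroxy-2,2'-bis(4-methoxyphenyl)-4H,4'H-[3,3'-bichromene]-4,4'-dione | COc1ccc(cc1)-c1oc2cc(O)cc(O)c2c(=O)c1-c1c(-c2ccc(OC)cc2)oc2cc(O)cc(O)c2c1=O | intermediate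
14 | 5,5',7-trihydroxy-7'-methoxy-2,2'-bis(4-methoxyphenyl)-4H,4'H-[3,3'-bichromene]-4,4'-dione | COc1ccc(cc1)-c1oc2cc(OC)cc(O)c2c(=O)c1-c1c(-c2ccc(OC)cc2)oc2cc(O)cc(O)c2c1=O | intermediate
15 | 5,5',7-tris(benzyloxy)-7'-methoxy-2,2'-bis(4-methoxyphenyl)-4H,4'H-[3,3'-bichromene]-4,4'-dione | COc1ccc(cc1)-c1oc2cc(OC)cc(OCc3ccccc3)c2c(=O)c1-c1c(-c2ccc(OC)cc2)oc2cc(OCc3ccccc3)cc(OCc3ccccc3)c2c1=O | intermediate
16 | 5,5',7-tris(benzyloxy)-4,4'-bis{[diethoxy(methyl)silyl]oxy}-7'-methoxy-2,2'-bis(4-methoxyphenyl)-2H,2'H-3,3'-bichromene, C2 and C2' arranged in space as in 17 (formally 2R,2'R, because C3 now outranks the aryl group) | COc1ccc([C@H]2Oc3cc(OCc4ccccc4)cc(OCc4ccccc4)c3C(O[Si](C)(OCC)OCC)=C2C2=C(O[Si](C)(OCC)OCC)c3c(OCc4ccccc4)cc(OC)cc3O[C@@H]2c2ccc(OC)cc2)cc1 | intermediate (not isolated)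
17 | (2S,2'S,3S,3'S)-5,5',7-tris(benzyloxy)-7'-methoxy-2,2'-bis(4-methoxyphenyl)-[3,3'-bichromane]-4,4'-dione (both rings 2,3-cis) | COc1ccc([C@H]2Oc3cc(OCc4ccccc4)cc(OCc4ccccc4)c3C(=O)[C@H]2[C@@H]2C(=O)c3c(OCc4ccccc4)cc(OC)cc3O[C@@H]2c2ccc(OC)cc2)cc1 | intermediate
18 | (2S,2'S,3S,3'S)-5,5',7-trihydroxy-7'-methoxy-2,2'-bis(4-methoxyphenyl)-[3,3'-bichromane]-4,4'-dione (both rings 2,3-cis) | COc1ccc([C@H]2Oc3cc(O)cc(O)c3C(=O)[C@H]2[C@@H]2C(=O)c3c(O)cc(OC)cc3O[C@@H]2c2ccc(OC)cc2)cc1 | target

Total step count: 11. Longest linear sequence: 11 steps (1 to 18; 2 and 7 enter along the way).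

## Steps least certain to work

**Step 10 (proposed new method).**
- What may go wrong: hydride transfer to the tetrasubstituted, donor-substituted C2=C3 bond may fail, or hydride may go to the C4 carbonyl instead. Facial control at the second chromone may be lost because the hindered C3–C3' axis rotates slowly and one rotamer may be mismatched with the catalyst. Protonation at C3 may occur syn to the aryl group and give a trans ring.
- Fallback, from 15, by known reactions: stoichiometric conjugate reduction with LiBH(sBu)3 in THF at −78 °C, followed by inverse quench into cold acetic acid, should give the cis rings without absolute control. The products would be 17, its enantiomer (2R,2'R,3R,3'R)-5,5',7-tris(benzyloxy)-7'-methoxy-2,2'-bis(4-methoxyphenyl)-[3,3'-bichromane]-4,4'-dione F1, and the racemic unlike cis,cis diastereomer rac-(2S,2'R,3S,3'R)-5,5',7-tris(benzyloxy)-7'-methoxy-2,2'-bis(4-methoxyphenyl)-[3,3'-bichromane]-4,4'-dione F2. F2 would be removed on silica and F1 by preparative chromatography on a cellulose tris(3,5-dimethylphenylcarbamate) phase. The route is rejoined at 17, at the cost of most of the material.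

**Step 6 (key step).**
- What may go wrong: aldol closure to resorcylate esters may compete with Claisen closure. Methoxide may cleave the side-chain 1,3-diketone (retro-Claisen), which undoes step 5, or add to an arylidene carbon. Only one of the two rings may close.
- Fallback, from 6: 1,3,5-tris(methoxymethoxy)benzene F3 is lithiated between two of its ether groups (n-BuLi, THF, 0 °C) to [2,4,6-tris(methoxymethoxy)phenyl]lithium F4. F4 is acylated twice by diester 6 to give (2E,3E)-2,3-bis(4-methoxybenzylidene)-1,4-bis[2,4,6-tris(methoxymethoxy)phenyl]butane-1,4-dione F5, the doubly ortho-substituted aryl ketone being too hindered for a second addition. HCl in methanol removes the six acetals, and the route is rejoined at 11. This gives up the pyrone construction of rings A.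

**Step 5.**
- What may go wrong: the dianion may add in conjugate fashion to the arylidene ester. The second acylation of the hindered, deactivated ester may stall. Proton transfer from the product may consume the nucleophile.
- Fallback, from 6, by aldol addition and oxidation in place of acylation: iBu2AlH reduces both esters to (2E,3E)-2,3-bis(4-methoxybenzylidene)butane-1,4-diol F6. Swern oxidation gives (2E,3E)-2,3-bis(4-methoxybenzylidene)succinaldehyde F7. Dianion 8 adds to both aldehyde groups to give 6,6'-[(3E,4E)-2,5-dihydroxy-3,4-bis(4-methoxybenzylidene)hexane-1,6-diyl]bis(4-hydroxy-2H-pyran-2-one) F8 as a mixture of diastereomers. MnO2 oxidises the two allylic alcohols, and the route is rejoined at 9.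

**Step 7.**
- What may go wrong: the free phloroglucinol rings may be iodinated. HI may be lost toward the exocyclic C3=C3' alkene instead of toward C2. The reaction may stop after one dehydrogenation.
- Fallback, from 11: ring closure with NaOAc in ethanol and isolation of 12. Ac2O in pyridine then gives 5,5',7,7'-tetraacetoxy-2,2'-bis(4-methoxyphenyl)-[3,3'-bichromane]-4,4'-dione F9 as a mixture of diastereomers. DDQ in dioxane at reflux removes hydride from the benzylic, oxygen-bearing C2, so the double bond can only form toward C3, and gives 5,5',7,7'-tetraacetoxy-2,2'-bis(4-methoxyphenyl)-4H,4'H-[3,3'-bichromene]-4,4'-dione F10. K2CO3 in methanol removes the acetates, and the route is rejoined at 13.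

## Further compounds

F1 | step 10 | (2R,2'R,3R,3'R)-5,5',7-tris(benzyloxy)-7'-methoxy-2,2'-bis(4-methoxyphenyl)-[3,3'-bichromane]-4,4'-dione (enantiomer of 17) | COc1ccc([C@@H]2Oc3cc(OCc4ccccc4)cc(OCc4ccccc4)c3C(=O)[C@@H]2[C@H]2C(=O)c3c(OCc4ccccc4)cc(OC)cc3O[C@H]2c2ccc(OC)cc2)cc1
F2 | step 10 | rac-(2S,2'R,3S,3'R)-5,5',7-tris(benzyloxy)-7'-methoxy-2,2'-bis(4-methoxyphenyl)-[3,3'-bichromane]-4,4'-dione (unlike cis,cis diastereomer, one enantiomer drawn) | COc1ccc([C@H]2Oc3cc(OCc4ccccc4)cc(OCc4ccccc4)c3C(=O)[C@H]2[C@H]2C(=O)c3c(OCc4ccccc4)cc(OC)cc3O[C@H]2c2ccc(OC)cc2)cc1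
F3 | step 6 | 1,3,5-tris(methoxymethoxy)benzene | COCOc1cc(OCOC)cc(OCOC)c1
F4 | step 6 | [2,4,6-tris(methoxymethoxy)phenyl]lithium | [Li]c1c(OCOC)cc(OCOC)cc1OCOC
F5 | step 6 | (2E,3E)-2,3-bis(4-methoxybenzylidene)-1,4-bis[2,4,6-tris(methoxymethoxy)phenyl]butane-1,4-dione | O=C(/C(=C/c1ccc(OC)cc1)C(=C/c1ccc(OC)cc1)\C(=O)c1c(OCOC)cc(OCOC)cc1OCOC)c1c(OCOC)cc(OCOC)cc1OCOC
F6 | step 5 | (2E,3E)-2,3-bis(4-methoxybenzylidene)butane-1,4-diol | OC/C(=C/c1ccc(OC)cc1)C(=C/c1ccc(OC)cc1)\CO
F7 | step 5 | (2E,3E)-2,3-bis(4-methoxybenzylidene)succinaldehyde | O=C/C(=C/c1ccc(OC)cc1)C(=C/c1ccc(OC)cc1)\C=O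
F8 | step 5 | 6,6'-[(3E,4E)-2,5-dihydroxy-3,4-bis(4-methoxybenzylidene)hexane-1,6-diyl]bis(4-hydroxy-2H-pyran-2-one), mixture of diastereomers | O=c1cc(O)cc(CC(O)/C(=C/c2ccc(OC)cc2)C(=C/c2ccc(OC)cc2)\C(O)Cc2cc(O)cc(=O)o2)o1
F9 | step 7 | 5,5',7,7'-tetraacetoxy-2,2'-bis(4-methoxyphenyl)-[3,3'-bichromane]-4,4'-dione, mixture of diastereomers | COc1ccc(C2Oc3cc(OC(C)=O)cc(OC(C)=O)c3C(=O)C2C2C(=O)c3c(OC(C)=O)cc(OC(C)=O)cc3OC2c2ccc(OC)cc2)cc1
F10 | step 7 | 5,5',7,7'-tetraacetoxy-2,2'-bis(4-methoxyphenyl)-4H,4'H-[3,3'-bichromene]-4,4'-dione | COc1ccc(cc1)-c1oc2cc(OC(C)=O)cc(OC(C)=O)c2c(=O)c1-c1c(-c2ccc(OC)cc2)oc2cc(OC(C)=O)cc(OC(C)=O)c2c1=O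
A1 | alternative 1 | 4-hydroxycinnamic acid | O=C(O)/C=C/c1ccc(O)cc1
A2 | alternative 1 | cis-fused exo,exo-4,8-bis(4-hydroxyphenyl)-3,7-dioxabicyclo[3.3.0]octane-2,6-dione | Oc1ccc(cc1)[C@H]1OC(=O)[C@H]2[C@@H]1C(=O)O[C@@H]2c1ccc(O)cc1
A3 | alternative 2 | 5,5',7,7'-tetrakis(benzyloxy)-3,3'-bichromone | O=c1c(-c2coc3cc(OCc4ccccc4)cc(OCc4ccccc4)c3c2=O)coc2cc(OCc3ccccc3)cc(OCc3ccccc3)c12
A4 | alternative 2 | 4-methoxyphenylboronic acid | COc1ccc(B(O)O)cc1
A5 | alternative 2 | (2S,2'S,3S,3'S)-5,5',7,7'-tetrakis(benzyloxy)-2,2'-bis(4-methoxyphenyl)-[3,3'-bichromane]-4,4'-dione | COc1ccc([C@H]2Oc3cc(OCc4ccccc4)cc(OCc4ccccc4)c3C(=O)[C@H]2[C@@H]2C(=O)c3c(OCc4ccccc4)cc(OCc4ccccc4)cc3O[C@@H]2c2ccc(OC)cc2)cc1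
A6 | alternative 3 | 2-(4-methoxycinnamoyl)-1-methylimidazole | COc1ccc(/C=C/C(=O)c2nccn2C)cc1
A7 | alternative 3 | all-trans head-to-head [3,4-bis(4-methoxyphenyl)cyclobutane-1,2-diyl]bis[(1-methylimidazol-2-yl)methanone] | Cn1ccnc1C(=O)[C@H]1[C@H](C(=O)c2nccn2C)[C@@H](c2ccc(OC)cc2)[C@@H]1c1ccc(OC)cc1
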